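**Plan**
- Retrosynthesis: the four benzyl ethers are removed last. Ring A is then cut at C1–C(=O) and at C6–O; both bonds form together when pentanoic acid adds across a C1–C6 aryne.
- Enabling feature: in ring A the pentanoyl carbon C1 and the hydroxyl carbon C6 are neighbours, and the C2 oxygen beside C1 polarises the aryne so that oxygen enters at C6 and the acyl carbon at C1.
- The C5–CH2 bond is cut next (Friedel–Crafts benzylation) into a ring A bromophenol and a ring B benzylic alcohol. Ring B is cut at C3'–C(=O) and C1'–CH2 back to 2,4,6-trihydroxytoluene.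
- Forward: both benzene rings are bought and no ring is formed. Ring A phenol comes from 3,5-dihydroxy-4-methylbenzoic acid (steps 1–4) and the ring B alcohol from 2,4,6-trihydroxytoluene (steps 5–9). They are joined at the methylene bridge (step 10), followed by C1 silane, C6 triflate, aryne insertion and hydrogenolysis (steps 11–14).
- Stereochemistry: the target has no stereocentre and no stereogenic double bond, so nothing has to be set.

Key step: step 13

Remark: ring A is numbered C1 (pentanoyl), C2 (OH), C3 (CH3), C4 (OH), C5 (CH2 bridge), C6 (OH); ring B is numbered C1' (CH2 bridge), C2' (OH), C3' (butanoyl), C4' (OH), C5' (CH3), C6' (OCH3). The silyl enol ether in 18 and 19 is drawn as the Z isomer; its geometry is without consequence because it is hydrolysed in the same step.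

**Route**

Step 1
Reactants: 1 3,5-dihydroxy-4-methylbenzoic acid
Product: 3 3,5-bis(benzyloxy)-4-methylbenzoic acid, via benzyl 3,5-bis(benzyloxy)-4-methylbenzoate 2 (not isolated)
Conditions: BnBr (3.3 equiv), K2CO3, DMF, 60 °C; then NaOH, MeOH–H2O, 70 °C; HCl work-up
Reagents that add atoms: benzyl bromide, BrCc1ccccc1; sodium hydroxide, [Na+].[OH-]
Why: Williamson alkylation benzylates both phenols and the carboxylate, and saponification of the benzyl ester in the same pot should leave only the acid free, since aryl benzyl ethers are inert to hydroxide.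

Step 2
Reactants: 3 3,5-bis(benzyloxy)-4-methylbenzoic acid
Product: 5 1-[3,5-bis(benzyloxy)-4-methylphenyl]ethan-1-one, via dilithium gem-diolate 4 (not isolated)
Conditions: MeLi (2.4 equiv), THF, 0 °C to rt; inverse quench into cold 1 M HCl
Reagents that add atoms: methyllithium, [Li]C
Why: Addition of methyllithium to a lithium carboxylate stops at the gem-diolate, which collapses to the methyl ketone only on acidic quench (carboxylic acid to methyl ketone with an organolithium).

Step 3
Reactants: 5 1-[3,5-bis(benzyloxy)-4-methylphenyl]ethan-1-one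
Product: 7 3,5-bis(benzyloxy)-4-methylphenol, via 3,5-bis(benzyloxy)-4-methylphenyl acetate 6 (not isolated)
Conditions: mCPBA, TFA (cat.), CH2Cl2, rt; aq. NaHCO3 wash; then K2CO3 (cat.), MeOH, rt
Reagents that add atoms: 3-chloroperoxybenzoic acid, OOC(=O)c1cccc(Cl)c1
Why: In the Baeyer–Villiger oxidation of an aryl methyl ketone the aryl group migrates in preference to methyl, and methanolysis of the resulting acetate should release the phenol whose hydroxyl sits para to the ring methyl.

Step 4
Reactants: 7 3,5-bis(benzyloxy)-4-methylphenol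
Product: 8 3,5-bis(benzyloxy)-2-bromo-4-methylphenol
Conditions: NBS (1.0 equiv), CH2Cl2, −78 to −20 °C
Reagents that add atoms: N-bromosuccinimide, BrN1C(=O)CCC1=O
Why: Electrophilic aromatic bromination can only occur at the two equivalent carbons ortho to the hydroxyl (the para carbon carries the methyl), and one equivalent at low temperature should stop at the monobromide because bromine deactivates the ring.

Step 5
Reactants: 9 2,4,6-trihydroxytoluene; 10 butanoyl chloride
Product: 11 1-(2,4,6-trihydroxy-3-methylphenyl)butan-1-one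
Conditions: AlCl3, PhNO2–CH2Cl2, 0 to 40 °C; aq. HCl work-up
Reagents that add atoms: none
Why: Friedel–Crafts acylation of the phloroglucinol nucleus takes place at one of its two equivalent free carbons and stops after one acyl group because the product is deactivated and chelated to aluminium.

Step 6
Reactants: 11 1-(2,4,6-trihydroxy-3-methylphenyl)butan-1-one
Product: 12 1-(2,6-dihydroxy-4-methoxy-3-methylphenyl)butan-1-one (aspidinol)
Conditions: Me2SO4 (1.0 equiv), K2CO3 (1.0 equiv), acetone, rt
Reagents that add atoms: dimethyl sulfate, COS(=O)(=O)OC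
Why: The 4-hydroxyl, para to the acyl group and not hydrogen-bonded to the carbonyl, is the most acidic, so one equivalent of base and dimethyl sulfate should methylate it in preference to the two chelated ortho hydroxyls (selective Williamson O-methylation).

Step 7
Reactants: 12 1-(2,6-dihydroxy-4-methoxy-3-methylphenyl)butan-1-one
Product: 13 1-[2,6-bis(benzyloxy)-4-methoxy-3-methylphenyl]butan-1-one
Conditions: BnBr (2.5 equiv), K2CO3, DMF, 70 °C
Reagents that add atoms: benzyl bromide, BrCc1ccccc1
Why: Forcing Williamson benzylation in a dipolar aprotic solvent should etherify both hydrogen-bonded ortho hydroxyls on oxygen and leave the free ring carbon untouched.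

Step 8
Reactants: 13 1-[2,6-bis(benzyloxy)-4-methoxy-3-methylphenyl]butan-1-one
Product: 15 2,4-bis(benzyloxy)-3-butanoyl-6-methoxy-5-methylbenzaldehyde, via aryl iminium chloride 14 (not isolated)
Conditions: (chloromethylene)dimethyliminium chloride, MeCN, 0 to 50 °C; then H2O
Reagents that add atoms: (chloromethylene)dimethyliminium chloride, C[N+](C)=CCl.[Cl-]; water, O
Why: Vilsmeier–Haack formylation should take the only unsubstituted ring carbon, which is ortho to the methoxy and one benzyloxy group and para to the other, the twisted butanoyl group deactivating it little, and hydrolysis of the iminium salt then gives the aldehyde.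

Step 9
Reactants: 15 2,4-bis(benzyloxy)-3-butanoyl-6-methoxy-5-methylbenzaldehyde
Product: 16 1-[2,6-bis(benzyloxy)-3-(hydroxymethyl)-4-methoxy-5-methylphenyl]butan-1-one
Conditions: NaBH4, THF–MeOH, −10 °C
Reagents that add atoms: none
Why: Chemoselective borohydride reduction should take the aldehyde and spare the butanoyl ketone, which is less electrophilic and shielded by two ortho benzyloxy groups.

Step 10
Reactants: 8 3,5-bis(benzyloxy)-2-bromo-4-methylphenol; 16 1-[2,6-bis(benzyloxy)-3-(hydroxymethyl)-4-methoxy-5-methylphenyl]butan-1-one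
Product: 17 1-[2,6-bis(benzyloxy)-3-{[2,4-bis(benzyloxy)-5-bromo-6-hydroxy-3-methylphenyl]methyl}-4-methoxy-5-methylphenyl]butan-1-one
Conditions: TsOH·H2O (10 mol%), HFIP–CH2Cl2, 0 °C to rt; 8 in 1.3-fold excess
Reagents that add atoms: none
Why: In this acid-catalysed Friedel–Crafts benzylation, ionisation of 16 gives a 2,4,6-trialkoxybenzyl cation whose own ring is fully substituted, while phenol 8 offers a single free carbon (C5, ortho to the hydroxyl and ortho/para to the benzyloxy groups), so only the C5–CH2 bond should form.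

Step 11
Reactants: 17 1-[2,6-bis(benzyloxy)-3-{[2,4-bis(benzyloxy)-5-bromo-6-hydroxy-3-methylphenyl]methyl}-4-methoxy-5-methylphenyl]butan-1-one
Product: 20 1-[2,6-bis(benzyloxy)-3-{[2,4-bis(benzyloxy)-6-hydroxy-3-methyl-5-(trimethylsilyl)phenyl]methyl}-4-methoxy-5-methylphenyl]butan-1-one, via bis-silylated bromide 18 (not isolated), via lithium phenolate 19 (not isolated)
Conditions: TMSOTf (2.4 equiv), Et3N, CH2Cl2, 0 °C to rt; filtration from pentane; then n-BuLi (1.1 equiv), THF, −78 °C; then MeOH, K2CO3 (cat.), 0 °C to rt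
Reagents that add atoms: trimethylsilyl trifluoromethanesulfonate, C[Si](C)(C)OS(=O)(=O)C(F)(F)F
Why: Silylation of the phenol and of the ketone enol masks the butanoyl carbonyl as a silyl enol ether, so that bromine–lithium exchange at C1 can be followed by the fast 1,3 oxygen-to-carbon silyl shift (retro-Brook rearrangement), and methanolysis then returns the ketone while the aryl–silicon bond is stable to base.

Step 12
Reactants: 20 1-[2,6-bis(benzyloxy)-3-{[2,4-bis(benzyloxy)-6-hydroxy-3-methyl-5-(trimethylsilyl)phenyl]methyl}-4-methoxy-5-methylphenyl]butan-1-one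
Product: 21 3,5-bis(benzyloxy)-2-{[2,4-bis(benzyloxy)-3-butanoyl-6-methoxy-5-methylphenyl]methyl}-4-methyl-6-(trimethylsilyl)phenyl trifluoromethanesulfonate
Conditions: Tf2O, pyridine, CH2Cl2, −20 to 0 °C
Reagents that add atoms: trifluoromethanesulfonic anhydride, O=S(=O)(OS(=O)(=O)C(F)(F)F)C(F)(F)F
Why: O-Sulfonylation of an ortho-silyl phenol with triflic anhydride and pyridine is the standard last step towards 2-(trimethylsilyl)aryl triflates and should leave the aryl silane and the hindered ketone untouched.

Step 13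
Reactants: 21 3,5-bis(benzyloxy)-2-{[2,4-bis(benzyloxy)-3-butanoyl-6-methoxy-5-methylphenyl]methyl}-4-methyl-6-(trimethylsilyl)phenyl trifluoromethanesulfonate; 22 pentanoic acid
Product: 24 1-[2,4-bis(benzyloxy)-5-{[2,4-bis(benzyloxy)-3-butanoyl-6-methoxy-5-methylphenyl]methyl}-6-hydroxy-3-methylphenyl]pentan-1-one, via ring A C1–C6 aryne 23 (not isolated)
Conditions: CsF (4 equiv), pentanoic acid (1.5 equiv), THF, 120 °C, sealed tube
Reagents that add atoms: none
Why: Fluoride attacks the C1 silicon and the C6 triflate leaves, releasing aryne 23; caesium pentanoate adds through oxygen at C6, the aryl anion left at C1 closes onto the neighbouring ester carbonyl to a four-membered alkoxide, and this opens to the ortho-acyl phenoxide, a net insertion of the aryne into the C–O bond of the acid. The closest known reaction type is the fluoride-induced aryne insertion into carboxylic acids that gives ortho-hydroxyaryl ketones in hot THF. No ring is kept (the four-membered ring is transient) and no stereocentre is formed. The selectivity needed is oxygen to C6 and carbon to C1: the C2 benzyloxy group next to the triple bond withdraws inductively, makes C6 the more electrophilic aryne carbon and stabilises the developing charge at C1, which should outweigh the steric effect of the C5 benzylic substituent. An aprotic solvent, high temperature and only a small excess of acid are chosen so that acyl transfer at C1 outruns protonation, and the carboxylate is kept in excess over the aryne so that it outruns capture by a ring B ether oxygen.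

Step 14
Reactants: 24 1-[2,4-bis(benzyloxy)-5-{[2,4-bis(benzyloxy)-3-butanoyl-6-methoxy-5-methylphenyl]methyl}-6-hydroxy-3-methylphenyl]pentan-1-one
Product: 25 1-{3-[(3-butanoyl-2,4-dihydroxy-6-methoxy-5-methylphenyl)methyl]-2,4,6-trihydroxy-5-methylphenyl}pentan-1-one (target)
Conditions: H2 (1 atm), 10% Pd/C, EtOAc–MeOH, rt
Reagents that add atoms: none
Why: Hydrogenolysis of the four aryl benzyl ethers over Pd/C is neutral, which avoids the acid- or base-induced scrambling of methylene-bridged phloroglucinols, and the hydrogen-bonded aryl ketones should not be reduced at atmospheric pressure.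

**Compound list**

1 | 3,5-dihydroxy-4-methylbenzoic acid | Cc1c(O)cc(C(=O)O)cc1O | starting material
2 | benzyl 3,5-bis(benzyloxy)-4-methylbenzoate | O=C(OCc1ccccc1)c1cc(OCc2ccccc2)c(C)c(OCc2ccccc2)c1 | intermediate
3 | 3,5-bis(benzyloxy)-4-methylbenzoic acid | OC(=O)c1cc(OCc2ccccc2)c(C)c(OCc2ccccc2)c1 | intermediate
4 | dilithium 1-[3,5-bis(benzyloxy)-4-methylphenyl]ethane-1,1-diolate | [Li+].[Li+].CC([O-])([O-])c1cc(OCc2ccccc2)c(C)c(OCc2ccccc2)c1 | intermediate
5 | 1-[3,5-bis(benzyloxy)-4-methylphenyl]ethan-1-one | CC(=O)c1cc(OCc2ccccc2)c(C)c(OCc2ccccc2)c1 | intermediate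
6 | 3,5-bis(benzyloxy)-4-methylphenyl acetate | CC(=O)Oc1cc(OCc2ccccc2)c(C)c(OCc2ccccc2)c1 | intermediate
7 | 3,5-bis(benzyloxy)-4-methylphenol | Oc1cc(OCc2ccccc2)c(C)c(OCc2ccccc2)c1 | intermediate
8 | 3,5-bis(benzyloxy)-2-bromo-4-methylphenol | Oc1cc(OCc2ccccc2)c(C)c(OCc2ccccc2)c1Br | intermediate
9 | 2,4,6-trihydroxytoluene | Cc1c(O)cc(O)cc1O | starting material
10 | butanoyl chloride | CCCC(Cl)=O | starting material
11 | 1-(2,4,6-trihydroxy-3-methylphenyl)butan-1-one | CCCC(=O)c1c(O)cc(O)c(C)c1O | intermediate
12 | 1-(2,6-dihydroxy-4-methoxy-3-methylphenyl)butan-1-one (aspidinol) | CCCC(=O)c1c(O)cc(OC)c(C)c1O | intermediate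
13 | 1-[2,6-bis(benzyloxy)-4-methoxy-3-methylphenyl]butan-1-one | CCCC(=O)c1c(OCc2ccccc2)cc(OC)c(C)c1OCc1ccccc1 | intermediate
14 | {[2,4-bis(benzyloxy)-3-butanoyl-6-methoxy-5-methylphenyl]methylidene}dimethylammonium chloride | C[N+](C)=Cc1c(OCc2ccccc2)c(C(=O)CCC)c(OCc2ccccc2)c(C)c1OC.[Cl-] | intermediate
15 | 2,4-bis(benzyloxy)-3-butanoyl-6-methoxy-5-methylbenzaldehyde | O=Cc1c(OCc2ccccc2)c(C(=O)CCC)c(OCc2ccccc2)c(C)c1OC | intermediate
16 | 1-[2,6-bis(benzyloxy)-3-(hydroxymethyl)-4-methoxy-5-methylphenyl]butan-1-one | OCc1c(OCc2ccccc2)c(C(=O)CCC)c(OCc2ccccc2)c(C)c1OC | intermediate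
17 | 1-[2,6-bis(benzyloxy)-3-{[2,4-bis(benzyloxy)-5-bromo-6-hydroxy-3-methylphenyl]methyl}-4-methoxy-5-methylphenyl]butan-1-one | Brc1c(OCc2ccccc2)c(C)c(OCc2ccccc2)c(Cc2c(OCc3ccccc3)c(C(=O)CCC)c(OCc3ccccc3)c(C)c2OC)c1O | intermediate
18 | {3,5-bis(benzyloxy)-2-bromo-6-[(2,4-bis(benzyloxy)-6-methoxy-5-methyl-3-{(1Z)-1-[(trimethylsilyl)oxy]but-1-en-1-yl}phenyl)methyl]-4-methylphenoxy}trimethylsilane | Brc1c(OCc2ccccc2)c(C)c(OCc2ccccc2)c(Cc2c(OCc3ccccc3)c(/C(O[Si](C)(C)C)=C/CC)c(OCc3ccccc3)c(C)c2OC)c1O[Si](C)(C)C | intermediate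
19 | lithium 3,5-bis(benzyloxy)-2-[(2,4-bis(benzyloxy)-6-methoxy-5-methyl-3-{(1Z)-1-[(trimethylsilyl)oxy]but-1-en-1-yl}phenyl)methyl]-4-methyl-6-(trimethylsilyl)phenolate | C[Si](C)(C)c1c(OCc2ccccc2)c(C)c(OCc2ccccc2)c(Cc2c(OCc3ccccc3)c(/C(O[Si](C)(C)C)=C/CC)c(OCc3ccccc3)c(C)c2OC)c1[O-].[Li+] | intermediate
20 | 1-[2,6-bis(benzyloxy)-3-{[2,4-bis(benzyloxy)-6-hydroxy-3-methyl-5-(trimethylsilyl)phenyl]methyl}-4-methoxy-5-methylphenyl]butan-1-one | C[Si](C)(C)c1c(OCc2ccccc2)c(C)c(OCc2ccccc2)c(Cc2c(OCc3ccccc3)c(C(=O)CCC)c(OCc3ccccc3)c(C)c2OC)c1O | intermediate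
21 | 3,5-bis(benzyloxy)-2-{[2,4-bis(benzyloxy)-3-butanoyl-6-methoxy-5-methylphenyl]methyl}-4-methyl-6-(trimethylsilyl)phenyl trifluoromethanesulfonate | C[Si](C)(C)c1c(OCc2ccccc2)c(C)c(OCc2ccccc2)c(Cc2c(OCc3ccccc3)c(C(=O)CCC)c(OCc3ccccc3)c(C)c2OC)c1OS(=O)(=O)C(F)(F)F | intermediate
22 | pentanoic acid | CCCCC(=O)O | starting material
23 | ring A C1–C6 aryne: 1-{2,6-bis(benzyloxy)-3-[(2,4-bis(benzyloxy)-3-methylcyclohexa-1,3-dien-5-yn-1-yl)methyl]-4-methoxy-5-methylphenyl}butan-1-one | C1#CC(OCc2ccccc2)=C(C)C(OCc2ccccc2)=C1Cc1c(OCc2ccccc2)c(C(=O)CCC)c(OCc2ccccc2)c(C)c1OC | intermediate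
24 | 1-[2,4-bis(benzyloxy)-5-{[2,4-bis(benzyloxy)-3-butanoyl-6-methoxy-5-methylphenyl]methyl}-6-hydroxy-3-methylphenyl]pentan-1-one | CCCCC(=O)c1c(OCc2ccccc2)c(C)c(OCc2ccccc2)c(Cc2c(OCc3ccccc3)c(C(=O)CCC)c(OCc3ccccc3)c(C)c2OC)c1O | intermediate
25 | 1-{3-[(3-butanoyl-2,4-dihydroxy-6-methoxy-5-methylphenyl)methyl]-2,4,6-trihydroxy-5-methylphenyl}pentan-1-one | CCCCC(=O)c1c(O)c(C)c(O)c(Cc2c(O)c(C(=O)CCC)c(O)c(C)c2OC)c1O | target

**Step count and risks**

Total step count: 14. Longest linear sequence: 10 steps (steps 5–9, then 10–14, from 2,4,6-trihydroxytoluene); the ring A branch (steps 1–4) joins at step 10.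

Steps most likely to fail:

1. Step 13 (aryne insertion). Three processes could take over:
   - the C1 aryl anion may be protonated before it reaches the ester carbonyl, leaving an aryl pentanoate without the C–C bond;
   - the aryne may be captured within the molecule by an ether oxygen of ring B;
   - fluoride may remove silicon without loss of triflate.

   The fallback introduces the pentanoyl group by electrophilic acylation and sets out from phenol 7 and alcohol 16. Benzylation of 7 (threefold excess, so that only one of its two equivalent ortho carbons reacts) with 16 under the conditions of step 10 should give 1-[2,6-bis(benzyloxy)-3-{[2,4-bis(benzyloxy)-6-hydroxy-3-methylphenyl]methyl}-4-methoxy-5-methylphenyl]butan-1-one F1. Its only free ring A carbon is C1, ortho and para to the two benzyloxy groups. Friedel–Crafts acylation with excess pentanoic acid 22 and trifluoroacetic anhydride (CH2Cl2, 0 °C) should acylate C1 and the C6 oxygen, giving 3,5-bis(benzyloxy)-2-{[2,4-bis(benzyloxy)-3-butanoyl-6-methoxy-5-methylphenyl]methyl}-4-methyl-6-pentanoylphenyl pentanoate F2. Methanolysis of the aryl ester (K2CO3, MeOH) comes back to the route at 24.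

2. Step 11 (silylation in the presence of the ring B ketone). Enol silylation may be incomplete, leaving the carbonyl open to addition or deprotonation by butyllithium, or butyllithium may attack the O–Si bond instead of bromine, so that the arene is protonated without gaining silicon. The fallback installs silicon before the fragments are joined and sets out from bromophenol 8. O-Silylation with hexamethyldisilazane should give [3,5-bis(benzyloxy)-2-bromo-4-methylphenoxy]trimethylsilane F3. n-BuLi in THF at −78 °C (bromine–lithium exchange, retro-Brook shift, with no ketone present) should give 3,5-bis(benzyloxy)-4-methyl-2-(trimethylsilyl)phenol F4. Benzylation of F4 with alcohol 16 is then run in neat HFIP at 0 °C without added acid, to limit protodesilylation and ipso attack at the silylated carbon, and comes back to the route at 20.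

3. Step 10 (fragment union). The ring B cation may attack the ipso carbon of a second molecule of 16 with loss of formaldehyde, or the new diarylmethane may be cleaved and scrambled by the acid. The fallback reverses the roles of the rings and sets out from bromophenol 8 and arene 13. Ortho-formylation of 8 (MgCl2, Et3N, paraformaldehyde, MeCN, reflux) should give 2,4-bis(benzyloxy)-5-bromo-6-hydroxy-3-methylbenzaldehyde F5. NaBH4 reduction should give 3,5-bis(benzyloxy)-2-bromo-6-(hydroxymethyl)-4-methylphenol F6. Acid-catalysed condensation of F6 (through its ortho-hydroxybenzyl cation) with the single free ring carbon of 13 comes back to the route at 17, and steps 8 and 9 are then not needed.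

Further compounds
F1 | step 13 | 1-[2,6-bis(benzyloxy)-3-{[2,4-bis(benzyloxy)-6-hydroxy-3-methylphenyl]methyl}-4-methoxy-5-methylphenyl]butan-1-one | CCCC(=O)c1c(OCc2ccccc2)c(Cc2c(O)cc(OCc3ccccc3)c(C)c2OCc2ccccc2)c(OC)c(C)c1OCc1ccccc1
F2 | step 13 | 3,5-bis(benzyloxy)-2-{[2,4-bis(benzyloxy)-3-butanoyl-6-methoxy-5-methylphenyl]methyl}-4-methyl-6-pentanoylphenyl pentanoate | CCCCC(=O)Oc1c(C(=O)CCCC)c(OCc2ccccc2)c(C)c(OCc2ccccc2)c1Cc1c(OCc2ccccc2)c(C(=O)CCC)c(OCc2ccccc2)c(C)c1OC
F3 | step 11 | [3,5-bis(benzyloxy)-2-bromo-4-methylphenoxy]trimethylsilane | C[Si](C)(C)Oc1cc(OCc2ccccc2)c(C)c(OCc2ccccc2)c1Br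
F4 | step 11 | 3,5-bis(benzyloxy)-4-methyl-2-(trimethylsilyl)phenol | C[Si](C)(C)c1c(O)cc(OCc2ccccc2)c(C)c1OCc1ccccc1
F5 | step 10 | 2,4-bis(benzyloxy)-5-bromo-6-hydroxy-3-methylbenzaldehyde | O=Cc1c(O)c(Br)c(OCc2ccccc2)c(C)c1OCc1ccccc1
F6 | step 10 | 3,5-bis(benzyloxy)-2-bromo-6-(hydroxymethyl)-4-methylphenol | OCc1c(O)c(Br)c(OCc2ccccc2)c(C)c1OCc1ccccc1
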